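**Retrosynthetic overview**
1. The target is catechin-(4α→8)-gallocatechin-(4β→8)-catechin. All nine rings (A, B and C of each unit) are bought: (+)-taxifolin gives the upper unit, (+)-dihydromyricetin the middle unit and (+)-catechin the lower unit. Only the two C4–C8 bonds have to be made.
2. Both bonds are disconnected together and intramolecularly, from an open "triad" held by two temporary straps.
3. Strap one is an m-xylylene bis-ether between the two 5-oxygens, the chelated OH groups that survive mild benzylation. It lies in the plane of the upper cation, fits C8 but not C6, and is cleaved in the final hydrogenolysis.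
4. Strap two is a glutarate between the two 3-oxygens. It brings the lower catechin onto the β face of the middle unit, which gives the contra-steric 3,4-cis bond.
5. Ring order: the 14-membered cyclophane (upper bond) forms first, then the 14-membered macrolactone (lower bond), in one flask. Both temporary rings are opened in the last two steps.

Assumption: the SMILES is read as upper bond 3,4-trans (4α), lower bond 3,4-cis (4β), every C2 R and every C3 S. The 4-OMe epimers of 9 and 13 are drawn as 4β because C4 is ionised later.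

**Step 1**
Reactants: 1 (+)-catechin
Product: 2 5,7,3',4'-tetra-O-benzyl-(+)-catechin (3-OH free)
Conditions: BnBr (4.4 equiv), K2CO3, DMF, 0 °C to rt, Ar
Reagents that add atoms: benzyl bromide, BrCc1ccccc1
Why: Williamson etherification in which carbonate deprotonates only the four phenols, so the secondary 3-OH stays free and no stereocentre is touched.

**Step 2**
Reactants: 2 tetra-O-benzylcatechin; 3 glutaric anhydride
Product: 4 tetra-O-benzylcatechin 3-O-hemiglutarate (free carboxylic acid)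
Conditions: DMAP, pyridine, CH2Cl2, rt
Reagents that add atoms: none
Why: DMAP-catalysed ring-opening acylation of a cyclic anhydride by the only free hydroxyl group, with C3 retained because the C–O bond is not broken.

**Step 3**
Reactants: 5 (+)-dihydromyricetin (2R,3R)
Product: 6 7,3',4',5'-tetra-O-benzyldihydromyricetin (3-OH and chelated 5-OH free)
Conditions: BnBr (4.2 equiv), K2CO3, acetone, rt, Ar
Reagents that add atoms: benzyl bromide, BrCc1ccccc1
Why: Williamson etherification under mild base, in which the 5-OH hydrogen-bonded to C4=O and the 3-OH do not react and the base-sensitive trans ketol is spared forcing conditions.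

**Step 4**
Reactants: 4 hemiglutarate; 6 tetra-O-benzyldihydromyricetin
Product: 7 glutarate diester ketone (one end on O3 of 6, the other on O3 of the catechin unit; 5-OH free)
Conditions: DCC, DMAP (cat.), CH2Cl2, 0 °C
Reagents that add atoms: none
Why: Steglich esterification that takes place at the 3-OH only, because the 5-OH is locked in the hydrogen bond to the ketone; no stereocentre changes.

**Step 5**
Reactants: 7 glutarate diester ketone
Product: 9 glutarate diester of 4β-methoxy-7,3',4',5'-tetra-O-benzylgallocatechin (5-OH free) and tetra-O-benzylcatechin, via 4-ol 8 (not isolated)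
Conditions: NaBH4, CeCl3·7H2O, THF–MeOH, −40 °C; then PPTS, MeOH–CH2Cl2, 0 °C
Reagents that add atoms: methanol, CO
Why: Luche 1,2-reduction followed by A-ring-assisted SN1 exchange of the benzylic 4-OH with solvent methanol, which outcompetes the strapped arene; the C4 configuration is irrelevant because it is erased in step 10.

**Step 6**
Reactants: 10 (+)-taxifolin (2R,3R)
Product: 11 7,3',4'-tri-O-benzyltaxifolin (3-OH and chelated 5-OH free)
Conditions: BnBr (3.2 equiv), K2CO3, acetone, rt, Ar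
Reagents that add atoms: benzyl bromide, BrCc1ccccc1
Why: Williamson etherification with the same chelation-based selectivity as in step 3.

**Step 7**
Reactants: 11 tri-O-benzyltaxifolin
Product: 13 4β-methoxy-7,3',4'-tri-O-benzylcatechin (3-OH and 5-OH free), via flavan-3,4-diol 12 (not isolated)
Conditions: NaBH4, THF–MeOH, 0 °C; then PPTS, MeOH, rt
Reagents that add atoms: methanol, CO
Why: Ketone reduction then SN1 methanolysis of the benzylic alcohol in neat methanol; C2 and C3 are untouched and become the (2R,3S) pair of a catechin unit.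

**Step 8**
Reactants: 13 4-methoxy triol derivative; 14 1,3-bis(bromomethyl)benzene
Product: 15 5-O-[3-(bromomethyl)benzyl] ether of 13
Conditions: 14 (5 equiv), K2CO3, acetone, 40 °C
Reagents that add atoms: none
Why: Williamson etherification of the now unchelated 5-phenol, with excess dibromide to stop at mono-alkylation; methoxide is too poor a leaving group for base-induced quinone methide formation.

**Step 9**
Reactants: 15 benzylic bromide; 9 strapped 5-phenol
Product: 16 open triad (upper and middle units joined O5–CH2–C6H4–CH2–O5; middle and lower units joined O3–glutaryl–O3; a 4-OMe on the upper and on the middle unit)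
Conditions: Cs2CO3, DMF, rt
Reagents that add atoms: none
Why: Williamson etherification between the only phenol and the only alkyl halide present; esters and benzylic methyl ethers tolerate dry carbonate.

**Step 10 (key step)**
Reactants: 16 open triad
Product: 18 macrobicycle holding both C4–C8 bonds (upper 4α and lower 4β), via cyclophane 17 (not isolated)
Conditions: BF3·OEt2 (3 equiv), 4 Å MS, CH2Cl2 (0.5 mM), −78 °C, 2 h; then warm to −20 °C, 4 h; aq NaHCO3
Reagents that add atoms: none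
Why: Proposed new method: this is a temperature-staged ("armed then disarmed") double intramolecular Friedel–Crafts alkylation in which at −78 °C only the upper 4-OMe (free 3-OH beside it) ionises, and the m-xylylene strap, which hangs from the peri 5-oxygen in the nodal plane of the cation and spans the roughly 5.7 Å O5···O5 distance (hand estimate from idealised geometry) of a C8 adduct but not the 3.0–4.4 Å of a C6 adduct, lets C8 of the middle unit enter anti to the 3-OH (3,4-trans, 4α), after which warming ionises the lower 4-OMe, which is retarded by its 3-O-acyl neighbour, and the glutarate strap on the β-oriented 3-oxygen brings C8 of the catechin onto the β face only (3,4-cis, 4β), so that two 14-membered rings and both missing stereocentres arise in one flask; the closest known reaction types are the Lewis-acid coupling of 4-alkoxyflavans, its diester-tethered intramolecular variant that gives 3,4-cis products, and armed/disarmed donor sequencing in glycosylation.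

**Step 11**
Reactants: 18 macrobicycle
Product: 19 m-xylylene-bridged undeca-O-benzyl trimer (all three 3-OH free)
Conditions: K2CO3 (cat.), MeOH–THF, rt
Reagents that add atoms: none
Why: Zemplén-type transesterification opens the macrolactone at both acyl–oxygen bonds, so C3 of both units is retained and the interflavan bonds see no acid.

**Step 12**
Reactants: 19 bridged undeca-O-benzyl trimer
Product: 20 catechin-(4α→8)-gallocatechin-(4β→8)-catechin (target)
Conditions: H2 (1 atm), Pd(OH)2/C, THF–MeOH–H2O, rt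
Reagents that add atoms: none
Why: Catalytic hydrogenolysis cleaves the eleven benzyl ethers and the two benzylic C–O bonds of the xylylene strap under neutral conditions that leave the interflavan bonds and all stereocentres intact.

**Compound list**

1 | (+)-catechin | Oc1cc(O)c2c(c1)O[C@H](c1ccc(O)c(O)c1)[C@@H](O)C2 | starting material

2 | 5,7,3',4'-tetra-O-benzyl-(+)-catechin | O[C@H]1Cc2c(OCc3ccccc3)cc(OCc3ccccc3)cc2O[C@@H]1c1ccc(OCc2ccccc2)c(OCc2ccccc2)c1 | intermediate

3 | glutaric anhydride | O=C1CCCC(=O)O1 | starting material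

4 | tetra-O-benzylcatechin 3-O-hemiglutarate | OC(=O)CCCC(=O)O[C@H]1Cc2c(OCc3ccccc3)cc(OCc3ccccc3)cc2O[C@@H]1c1ccc(OCc2ccccc2)c(OCc2ccccc2)c1 | intermediate

5 | (+)-dihydromyricetin | Oc1cc(O)c2c(c1)O[C@H](c1cc(O)c(O)c(O)c1)[C@@H](O)C2=O | starting material

6 | 7,3',4',5'-tetra-O-benzyldihydromyricetin | O[C@H]1C(=O)c2c(O)cc(OCc3ccccc3)cc2O[C@@H]1c1cc(OCc2ccccc2)c(OCc2ccccc2)c(OCc2ccccc2)c1 | intermediate

7 | glutarate diester ketone | C(CC(=O)O[C@H]1C(=O)c2c(O)cc(OCc3ccccc3)cc2O[C@@H]1c1cc(OCc2ccccc2)c(OCc2ccccc2)c(OCc2ccccc2)c1)CC(=O)O[C@H]1Cc2c(OCc3ccccc3)cc(OCc3ccccc3)cc2O[C@@H]1c1ccc(OCc2ccccc2)c(OCc2ccccc2)c1 | intermediate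

8 | glutarate diester 4-ol (3,4-trans, 4α-OH) | C(CC(=O)O[C@H]1[C@H](O)c2c(O)cc(OCc3ccccc3)cc2O[C@@H]1c1cc(OCc2ccccc2)c(OCc2ccccc2)c(OCc2ccccc2)c1)CC(=O)O[C@H]1Cc2c(OCc3ccccc3)cc(OCc3ccccc3)cc2O[C@@H]1c1ccc(OCc2ccccc2)c(OCc2ccccc2)c1 | intermediate (not isolated)

9 | glutarate diester, middle unit 4β-OMe and 5-OH free | C(CC(=O)O[C@H]1[C@@H](OC)c2c(O)cc(OCc3ccccc3)cc2O[C@@H]1c1cc(OCc2ccccc2)c(OCc2ccccc2)c(OCc2ccccc2)c1)CC(=O)O[C@H]1Cc2c(OCc3ccccc3)cc(OCc3ccccc3)cc2O[C@@H]1c1ccc(OCc2ccccc2)c(OCc2ccccc2)c1 | intermediate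

10 | (+)-taxifolin | Oc1cc(O)c2c(c1)O[C@H](c1ccc(O)c(O)c1)[C@@H](O)C2=O | starting material

11 | 7,3',4'-tri-O-benzyltaxifolin | O[C@H]1C(=O)c2c(O)cc(OCc3ccccc3)cc2O[C@@H]1c1ccc(OCc2ccccc2)c(OCc2ccccc2)c1 | intermediate

12 | 7,3',4'-tri-O-benzyl flavan-3,4-diol (2R,3S,4R) | O[C@H]1[C@H](O)c2c(O)cc(OCc3ccccc3)cc2O[C@@H]1c1ccc(OCc2ccccc2)c(OCc2ccccc2)c1 | intermediate (not isolated)

13 | 4β-methoxy-7,3',4'-tri-O-benzylcatechin | O[C@H]1[C@@H](OC)c2c(O)cc(OCc3ccccc3)cc2O[C@@H]1c1ccc(OCc2ccccc2)c(OCc2ccccc2)c1 | intermediate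

14 | 1,3-bis(bromomethyl)benzene | BrCc1cccc(CBr)c1 | starting material

15 | 5-O-[3-(bromomethyl)benzyl] ether of 13 | O[C@H]1[C@@H](OC)c2c(OCc3cccc(CBr)c3)cc(OCc3ccccc3)cc2O[C@@H]1c1ccc(OCc2ccccc2)c(OCc2ccccc2)c1 | intermediate

16 | open doubly strapped triad | O[C@H]1[C@@H](OC)c2c(OCc3cccc(COc4cc(OCc5ccccc5)cc5O[C@H](c6cc(OCc7ccccc7)c(OCc7ccccc7)c(OCc7ccccc7)c6)[C@@H](OC(=O)CCCC(=O)O[C@H]6Cc7c(OCc8ccccc8)cc(OCc8ccccc8)cc7O[C@@H]6c6ccc(OCc7ccccc7)c(OCc7ccccc7)c6)[C@@H](OC)c45)c3)cc(OCc3ccccc3)cc2O[C@@H]1c1ccc(OCc2ccccc2)c(OCc2ccccc2)c1 | intermediate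

17 | 14-membered cyclophane (upper 4α C4–C8 bond closed, lower 4-OMe intact) | O[C@H]1[C@H]%10c2c(OCc3cccc(COc4cc(OCc5ccccc5)c%10c5O[C@H](c6cc(OCc7ccccc7)c(OCc7ccccc7)c(OCc7ccccc7)c6)[C@@H](OC(=O)CCCC(=O)O[C@H]6Cc7c(OCc8ccccc8)cc(OCc8ccccc8)cc7O[C@@H]6c6ccc(OCc7ccccc7)c(OCc7ccccc7)c6)[C@@H](OC)c45)c3)cc(OCc3ccccc3)cc2O[C@@H]1c1ccc(OCc2ccccc2)c(OCc2ccccc2)c1 | intermediate (not isolated)

18 | macrobicycle (cyclophane plus macrolactone, both C4–C8 bonds) | O[C@H]1[C@H]%10c2c(OCc3cccc(COc4cc(OCc5ccccc5)c%10c5O[C@H](c6cc(OCc7ccccc7)c(OCc7ccccc7)c(OCc7ccccc7)c6)[C@@H](OC(=O)CCCC(=O)O[C@H]6Cc7c(OCc8ccccc8)cc(OCc8ccccc8)c%11c7O[C@@H]6c6ccc(OCc7ccccc7)c(OCc7ccccc7)c6)[C@@H]%11c45)c3)cc(OCc3ccccc3)cc2O[C@@H]1c1ccc(OCc2ccccc2)c(OCc2ccccc2)c1 | intermediate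

19 | m-xylylene-bridged undeca-O-benzyl trimer | O[C@H]1[C@H]%10c2c(OCc3cccc(COc4cc(OCc5ccccc5)c%10c5O[C@H](c6cc(OCc7ccccc7)c(OCc7ccccc7)c(OCc7ccccc7)c6)[C@@H](O)[C@@H](c6c(OCc7ccccc7)cc(OCc7ccccc7)c7c6O[C@H](c6ccc(OCc8ccccc8)c(OCc8ccccc8)c6)[C@@H](O)C7)c45)c3)cc(OCc3ccccc3)cc2O[C@@H]1c1ccc(OCc2ccccc2)c(OCc2ccccc2)c1 | intermediate

20 | catechin-(4α→8)-gallocatechin-(4β→8)-catechin | Oc1cc(O)c2c(c1)O[C@H](c1ccc(O)c(O)c1)[C@@H](O)[C@@H]2c1c(O)cc(O)c2c1O[C@H](c1cc(O)c(O)c(O)c1)[C@@H](O)[C@H]2c1c(O)cc(O)c2c1O[C@H](c1ccc(O)c(O)c1)[C@@H](O)C2 | target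

**Totals**
- Total step count: 12.
- Longest linear sequence: 8 (steps 1, 2, 4, 5, 9, 10, 11, 12).

**Steps most likely to fail**

Step 10 (double closure). The risks are wrong pairing, a strained cyclophane, or incomplete face selectivity at the upper cation. The fallback gives up the xylylene strap and makes the two bonds in separate operations. It sets out from 9 and 2 and returns at 20. Compound 9 is benzylated at O5 (BnBr, K2CO3) to the fully protected strapped diester F1. BF3·OEt2 at high dilution then closes only the 14-membered macrolactone F2, and K2CO3/MeOH frees the nona-O-benzyl 3,4-cis dimer F3. Separately, 2 is oxidised with DDQ in the presence of methanol to the 4β-methoxy electrophile F4. F4 is coupled intermolecularly with an excess of F3 (TMSOTf, CH2Cl2, −78 °C) to the trideca-O-benzyl trimer F5, and hydrogenolysis of F5 over Pd(OH)2/C gives 20.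

Step 5 (reduction next to the 3-O-ester). The risks are acyl migration to O4, transesterification, or early cyclisation. The fallback installs the ester only after the ketone is gone and builds the xylylene strap from the middle unit. It sets out from 6 and returns at 16. Compound 6 is reduced (NaBH4) and methanolysed (PPTS, MeOH) to 4β-methoxy-7,3',4',5'-tetra-O-benzylgallocatechin F6. The 5-phenol of F6 is alkylated with excess 14 (K2CO3) to the benzylic bromide F7. The single remaining 3-OH is esterified with 4 (DCC, DMAP) to the strapped bromide F8, and F8 alkylates the 5-phenol of 13 (Cs2CO3, DMF) to give 16.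

Step 9 (carbonate-mediated union of two large fragments at a hindered peri phenol). The fallback replaces base alkylation by redox-neutral Mitsunobu etherification. It sets out from 13 and 9 and returns at 16. Compound 13 is coupled with excess 1,3-benzenedimethanol (PPh3, DIAD, THF) to the 5-O-[3-(hydroxymethyl)benzyl] ether F9. The primary benzylic alcohol of F9 is then coupled with the phenol of 9 under the same conditions to give 16.

**Further compounds**

F1 | step 10 | glutarate diester of 4β-methoxy-penta-O-benzylgallocatechin and tetra-O-benzylcatechin | C(CC(=O)O[C@H]1[C@@H](OC)c2c(OCc3ccccc3)cc(OCc3ccccc3)cc2O[C@@H]1c1cc(OCc2ccccc2)c(OCc2ccccc2)c(OCc2ccccc2)c1)CC(=O)O[C@H]1Cc2c(OCc3ccccc3)cc(OCc3ccccc3)cc2O[C@@H]1c1ccc(OCc2ccccc2)c(OCc2ccccc2)c1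

F2 | step 10 | 14-membered glutarate macrolactone with the 4β C4–C8 bond | C(CC(=O)O[C@H]1[C@@H]%10c2c(OCc3ccccc3)cc(OCc3ccccc3)cc2O[C@@H]1c1cc(OCc2ccccc2)c(OCc2ccccc2)c(OCc2ccccc2)c1)CC(=O)O[C@H]1Cc2c(OCc3ccccc3)cc(OCc3ccccc3)c%10c2O[C@@H]1c1ccc(OCc2ccccc2)c(OCc2ccccc2)c1

F3 | step 10 | nona-O-benzyl gallocatechin-(4β→8)-catechin | c1c(OCc2ccccc2)cc(OCc2ccccc2)c2c1O[C@H](c1cc(OCc3ccccc3)c(OCc3ccccc3)c(OCc3ccccc3)c1)[C@@H](O)[C@H]2c1c(OCc2ccccc2)cc(OCc2ccccc2)c2c1O[C@H](c1ccc(OCc3ccccc3)c(OCc3ccccc3)c1)[C@@H](O)C2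

F4 | step 10 | 4β-methoxy-5,7,3',4'-tetra-O-benzylcatechin | O[C@H]1[C@@H](OC)c2c(OCc3ccccc3)cc(OCc3ccccc3)cc2O[C@@H]1c1ccc(OCc2ccccc2)c(OCc2ccccc2)c1

F5 | step 10 | trideca-O-benzyl catechin-(4α→8)-gallocatechin-(4β→8)-catechin | c1(OCc2ccccc2)cc(OCc2ccccc2)c2c(c1)O[C@H](c1ccc(OCc3ccccc3)c(OCc3ccccc3)c1)[C@@H](O)[C@@H]2c1c(OCc2ccccc2)cc(OCc2ccccc2)c2c1O[C@H](c1cc(OCc3ccccc3)c(OCc3ccccc3)c(OCc3ccccc3)c1)[C@@H](O)[C@H]2c1c(OCc2ccccc2)cc(OCc2ccccc2)c2c1O[C@H](c1ccc(OCc3ccccc3)c(OCc3ccccc3)c1)[C@@H](O)C2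

F6 | step 5 | 4β-methoxy-7,3',4',5'-tetra-O-benzylgallocatechin | O[C@H]1[C@@H](OC)c2c(O)cc(OCc3ccccc3)cc2O[C@@H]1c1cc(OCc2ccccc2)c(OCc2ccccc2)c(OCc2ccccc2)c1

F7 | step 5 | 5-O-[3-(bromomethyl)benzyl] ether of F6 | O[C@H]1[C@@H](OC)c2c(OCc3cccc(CBr)c3)cc(OCc3ccccc3)cc2O[C@@H]1c1cc(OCc2ccccc2)c(OCc2ccccc2)c(OCc2ccccc2)c1

F8 | step 5 | glutarate diester of F7 and tetra-O-benzylcatechin | C(CC(=O)O[C@H]1[C@@H](OC)c2c(OCc3cccc(CBr)c3)cc(OCc3ccccc3)cc2O[C@@H]1c1cc(OCc2ccccc2)c(OCc2ccccc2)c(OCc2ccccc2)c1)CC(=O)O[C@H]1Cc2c(OCc3ccccc3)cc(OCc3ccccc3)cc2O[C@@H]1c1ccc(OCc2ccccc2)c(OCc2ccccc2)c1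

F9 | step 9 | 5-O-[3-(hydroxymethyl)benzyl] ether of 13 | O[C@H]1[C@@H](OC)c2c(OCc3cccc(CO)c3)cc(OCc3ccccc3)cc2O[C@@H]1c1ccc(OCc2ccccc2)c(OCc2ccccc2)c1
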